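## The problem

The target **24** is a daucane: a cyclopentane (ring A, C1–C5) trans-fused along C1–C5 to a cycloheptane (ring B, C5–C10 and C1). It carries the angular methyl C15 on quaternary C1, an isopropyl carbinol at C4, a 4-hydroxybenzoate on O6, an exocyclic methylene C14 on C8 and a secondary allylic carbinol at C9. With β defined as the face of C15, the five stereocentres read 4β-OH, 5α-H, 6α-O-acyl and 9β-OH, so the C9 hydroxyl sits on the face of the angular methyl. C1 has no neighbour to lean on and must come from a catalyst. It can then steer C5 (a new bond at C5 forms anti to the bulkier C1 substituent), C5 steers C4 (nucleophile anti to the C5 side chain) and C6 (closed aldol transition state), and C15 screens the β face of C9 against an incoming hydride. The aryl ester on the hindered O6 will not survive organolithium, Grignard or alkaline conditions, and its phenol must be masked while the acid is activated. The tertiary C4 carbinol and the methylene-substituted allylic alcohol tolerate neither strong acid (dehydration, ionisation) nor conditions that move the 1,1-disubstituted alkene into the ring. The feature that makes the key step possible is that C9 is a carbinol bonded to C8, which bears the methylene C14. This is the adduct of a C7–C8(=C14) alkenyl metal and a C9 aldehyde, and the two arms (C10–C9 on C1, C6–C7–C8 on C5) stand trans on ring A, so ring B can be closed last at C8–C9.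

## Retrosynthesis

**24 ⇒ 23 (phenolic O–Si).** Only the phenol is uncovered in the last step. It must be masked from the moment the acid is activated, and a tert-butyldimethylsilyl aryl ether should pass DMAP, OsO4, CrCl2, periodinane and borohydride, then leave with buffered fluoride. The forward step must cleave it without acyl migration or ester hydrolysis.

**23 ⇒ 22 ⇒ 21 (C9–H).** The configuration at C9 is deliberately separated from the ring closure. Cutting C9–H leads to enone **22** and through it to alcohol **21** of either configuration. The face of C9 attacked in a seven-ring closure depends on which twist-chair the forming ring adopts. A hydride approaching the C9 carbonyl of the finished bicycle, by contrast, meets C15 on the β face in every accessible conformer. Two steps are spent, and in return nothing is asked of the diastereoselectivity of the key step.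

**21 ⇒ 20 (C8–C9, key disconnection).** Cutting between the methylene-bearing C8 and the carbinol C9 opens ring B and turns the allylic alcohol into an alkenyl iodide and an aldehyde. The neighbouring cuts are poorer: C7–C8 and C9–C10 have no functional handle on both ends, and C1–C10 would have to create the quaternary centre during a ring closure. Precursor **20** has one ring fewer, no medium ring, and already carries the full oxidation pattern including the ester. The forward reaction needs an alkenyl metal that adds to an aldehyde but ignores an ester, a silyl ether and a free tertiary alcohol, which points to chromium.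

**20 ⇒ 18 (C9=O from C9=CH2).** The aldehyde is unveiled from an allyl group through diol **19**, and only after the ester is in place. With O6 free, the C9 aldehyde would be held as a six-membered lactol (O6–C6–C5–C1–C10–C9). O4 lies on the face opposite the C10 arm and cannot interfere. The oxidant must distinguish the monosubstituted alkene from the iodoalkene.

**18 ⇒ 13 + 17 (O6–acyl).** The ester is cut to diol **13** and acid chloride **17**, which comes from acid **16** and 4-hydroxybenzoic acid **14** through the bis-silyl compound **15**. Acylating here rather than at the end is preferred because later two secondary hydroxyls (O6, O9) would compete, whereas in **13** the only competitor is the tertiary O4.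

**13 ⇒ 12 (C4–isopropyl).** Removing the isopropyl group gives β-hydroxy ketone **12**. The cyclopentanone is attacked anti to its C5 substituent, which is the sense needed for 4β-OH. The forward step must add a branched nucleophile to a hindered, enolisable ketone that also carries an iodoalkene.

**12 ⇒ 6 + 9 (C5–C6).** The aldol bond is cut to silyl enol ether **6** and 3-iodobut-3-enal **9**, made from but-3-yn-1-ol **7** through iodo alcohol **8**. The enolate required (through **10** and **11**) is the one on the side of the quaternary carbon. Deprotonation cannot give it, so it is stored as **6**. This cut brings in C6 with its oxygen and the complete C7–C8(I)=C14 unit in one step.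

**6 ⇒ 4 (C1–C15 and O–Si).** The methyl group is removed from C1, leading to enone **4**. The aluminium enolate **5** formed in the forward direction is silylated. Methyl is added last and allyl first because asymmetric conjugate addition of Me3Al to β-substituted cyclopentenones is established, whereas asymmetric conjugate allylation is not.

**4 ⇒ 1 + 2 (C1–C10).** Enone **4** comes from 3-ethoxycyclopent-2-en-1-one **1** and allylmagnesium bromide **2** through adduct **3**, by addition and carbonyl transposition.

## Roads not taken

**Alternative 1:** Both ring bonds to C1 (C1–C5 and C1–C10) are cut at once, leading to the aryl-tethered α-methyl diazoketone A1, whose benzene ring is the future ring B. In the forward direction Cu(MeCN)4PF6 with a chiral bis(oxazoline) decomposes A1. The metal-bound carbene adds across the arene bond C5–C10 and electrocyclic opening gives the cycloheptatriene A2 (intramolecular Buchner reaction).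
- Merits: a flat, easily assembled precursor. Two rings, two bonds and the quaternary centre form in one step. Oxygen at C6 and C9 and carbon C14 are already present as enol ethers and a methoxymethyl group.
- Weak points for this target:
  - Carbenes bearing an α-methyl group are prone to 1,2-hydride shift.
  - The benzylic tertiary C4 carbinol must be made enantiopure beforehand.
  - A2 has a C2 carbonyl that the target lacks.
  - C5, C6 and C9 are still trigonal, so the trans ring fusion, 6α-O and 9β-OH would all depend on late reductions of a flexible cycloheptadienone, beside a deoxygenation and conversion of the methoxymethyl group into the methylene.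
- Comparison: in bond-forming economy of the key step this road is better (two rings against one). The chosen plan sets against it that every sp3 centre except C9 is fixed before the ring closes and that only C9 needs an oxidation-state correction afterwards.

**Alternative 2:** C1–C15 and C4–C5 are cut, leading to the achiral cycloheptenone A3 with the isopropyl ketone on a two-carbon tether at C1 and a ketal at C9. In the forward direction Cu(OTf)2 with a chiral phosphoramidite delivers methyl from Me3Al to C1. The enolate so formed adds at C5 to the side-chain ketone and closes ring A, giving hydroxy ketone A4.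
- Merits: C1, C4, C5 and ring A arise in one catalytic step from an achiral ring. There is no medium-ring closure and no labile iodoaldehyde, and O6 and O9 are already differentiated. In steps to the bicyclic core this road is shorter than the chosen plan.
- Weak points for this target:
  - The enolate must add reversibly to a hindered isopropyl ketone.
  - The tether sits on C1 on the face opposite the new methyl and can reach C5 only on that same face, so the kinetic bicycle is cis-fused (H5 syn to C15), while A4 needs H5 anti.
  - Correcting this means base epimerisation at C5 of a β-hydroxy ketone that can fall apart by retro-aldol.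
  - C6 reduction, acylation, ketal removal, methylenation at C8 and C9 reduction still follow.
- Comparison: the chosen plan is longer to the core. It sets against this that the trans relation of the two arms comes from an intermolecular aldol whose steric bias points in the required direction.

**Alternative 3:** The carbon skeleton is made biocatalytically. A magnesium-dependent class 1 terpene synthase of the daucane family ionises farnesyl diphosphate A5 and closes both rings. A hydride shift and capture of water then give dauc-8-en-4β-ol A6 with C1, C4 and C5 set.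
- Merits: one step from a fermentable precursor, with complete control of three stereocentres and no protecting groups. For the carbon skeleton no chemical route can match it.
- Weak points for this target:
  - A6 has no oxygen at C6, and C6 is an unactivated methylene that is not even allylic, so 6α-hydroxylation needs a second selective oxidase or a long detour.
  - The C8 alkene must be moved to C8(14) with introduction of 9β-OH, for which an ene reaction with singlet oxygen offers neither secure regio- nor facial control.
  - An enzyme with exactly this product profile must be available.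
- Comparison: if both enzymes existed this would be the shortest road. The chosen plan sets against it that it needs no enzyme discovery and that O6 arrives with the aldol.

Key step: step 11

Assumption: daucane numbering is used for all intermediates and α/β name the faces of the bicycle with C15 as β; read this way the target SMILES is 1R,4R,5S,6S,9R with 4β-OH, 5α-H, 6α-acyloxy and 9β-OH.

## Route

Step 1
Reactants: 1 3-ethoxycyclopent-2-en-1-one; 2 allylmagnesium bromide
Product: 4 3-(prop-2-en-1-yl)cyclopent-2-en-1-one, via bromomagnesium 1-allyl-3-ethoxycyclopent-2-en-1-olate 3 (not isolated)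
Conditions: THF, 0 °C; then 1 M HCl, 0 °C
Reagents that add atoms: water, O
Why: 1,2-Addition of the allyl Grignard reagent to the vinylogous ester, then acid-induced loss of water and ethanol, transposes the carbonyl (Stork–Danheiser sequence); brief cold acid should keep the allyl double bond out of conjugation.

Step 2
Reactants: 4 3-(prop-2-en-1-yl)cyclopent-2-en-1-one
Product: 6 triethyl{[(3R)-3-methyl-3-(prop-2-en-1-yl)cyclopent-1-en-1-yl]oxy}silane, via dimethylaluminium enolate 5 (not isolated)
Conditions: Me3Al, Cu(OTf)2 (5 mol%), chiral sulfonate-bearing imidazolinium salt (carbene ligand precursor, 6 mol%), THF, −78 °C; then Et3SiOTf, −78 to 0 °C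
Reagents that add atoms: trimethylaluminium, C[Al](C)C; triethylsilyl trifluoromethanesulfonate, CC[Si](CC)(CC)OS(=O)(=O)C(F)(F)F
Why: Copper-catalysed asymmetric conjugate addition of Me3Al to a β-substituted cyclopentenone creates quaternary C1, the face being chosen by the carbene ligand (the antipode that gives 1R is used); O-silylation of the aluminium enolate stores the C4=C5 enolate regiochemistry in an isolable silyl enol ether.

Step 3
Reactants: 7 but-3-yn-1-ol
Product: 8 3-iodobut-3-en-1-ol
Conditions: NaI, Me3SiCl, H2O, MeCN, 23 °C
Reagents that add atoms: sodium iodide, [Na+].[I-]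
Why: Hydrogen iodide generated in the flask adds to the terminal alkyne in the Markovnikov sense, a standard route to 2-iodoalk-1-enes.

Step 4
Reactants: 8 3-iodobut-3-en-1-ol
Product: 9 3-iodobut-3-enal
Conditions: Dess–Martin periodinane, CH2Cl2, 0 to 23 °C; solution used at once
Reagents that add atoms: none
Why: Dess–Martin oxidation stops at the aldehyde under non-basic conditions; the β,γ-unsaturated aldehyde is not purified, so the double bond has no occasion to move into conjugation.

Step 5
Reactants: 6 triethyl{[(3R)-3-methyl-3-(prop-2-en-1-yl)cyclopent-1-en-1-yl]oxy}silane; 9 3-iodobut-3-enal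
Product: 12 (2S,3R)-2-[(1S)-1-hydroxy-3-iodobut-3-en-1-yl]-3-methyl-3-(prop-2-en-1-yl)cyclopentan-1-one, via lithium enolate 10 (not isolated), via chlorozinc enolate 11 (not isolated)
Conditions: MeLi, THF, 0 to 23 °C; ZnCl2, −78 °C; then 9, −78 °C
Reagents that add atoms: none
Why: MeLi cleaves the Si–O bond to the regiodefined enolate, ZnCl2 lowers its basicity, and the aldol addition should run through a closed Zimmerman–Traxler chair. The aldehyde should approach C5 on the face of the C15 methyl, away from the larger allyl group (5S), and the necessarily (E)-configured cyclic enolate with the aldehyde chain equatorial should give the anti aldol (6S).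

Step 6
Reactants: 12 (2S,3R)-2-[(1S)-1-hydroxy-3-iodobut-3-en-1-yl]-3-methyl-3-(prop-2-en-1-yl)cyclopentan-1-one
Product: 13 (1R,2S,3R)-2-[(1S)-1-hydroxy-3-iodobut-3-en-1-yl]-3-methyl-1-(propan-2-yl)-3-(prop-2-en-1-yl)cyclopentan-1-ol
Conditions: iPrMgCl, CeCl3, THF, −78 °C
Reagents that add atoms: isopropylmagnesium chloride, CC(C)[Mg]Cl
Why: Addition of the reagent made from iPrMgCl and CeCl3 (Imamoto conditions) should suppress enolisation, reduction and iodine–magnesium exchange; the nucleophile should add from the α face, anti to the adjacent C5 side chain, giving the 4β (4R) tertiary alcohol.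

Step 7
Reactants: 14 4-hydroxybenzoic acid
Product: 16 4-[(tert-butyldimethylsilyl)oxy]benzoic acid, via tert-butyldimethylsilyl 4-[(tert-butyldimethylsilyl)oxy]benzoate 15 (not isolated)
Conditions: TBSCl, imidazole, DMF, 23 °C; then AcOH, THF, H2O, 23 °C
Reagents that add atoms: tert-butyldimethylsilyl chloride, CC(C)(C)[Si](C)(C)Cl
Why: Both hydroxyl groups are silylated and the much more labile silyl ester is then hydrolysed selectively, leaving the aryl silyl ether; this is a standard protection sequence.

Step 8
Reactants: 16 4-[(tert-butyldimethylsilyl)oxy]benzoic acid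
Product: 17 4-[(tert-butyldimethylsilyl)oxy]benzoyl chloride
Conditions: (COCl)2, DMF (cat.), CH2Cl2, 0 to 23 °C
Reagents that add atoms: oxalyl chloride, O=C(Cl)C(=O)Cl
Why: Activation with oxalyl chloride and catalytic DMF gives the acid chloride under anhydrous conditions that should leave the aryl silyl ether intact.

Step 9
Reactants: 13 (1R,2S,3R)-2-[(1S)-1-hydroxy-3-iodobut-3-en-1-yl]-3-methyl-1-(propan-2-yl)-3-(prop-2-en-1-yl)cyclopentan-1-ol; 17 4-[(tert-butyldimethylsilyl)oxy]benzoyl chloride
Product: 18 (1S)-1-[(1S,2R,5R)-2-hydroxy-5-methyl-2-(propan-2-yl)-5-(prop-2-en-1-yl)cyclopentyl]-3-iodobut-3-en-1-yl 4-[(tert-butyldimethylsilyl)oxy]benzoate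
Conditions: Et3N, DMAP, CH2Cl2, 0 to 23 °C
Reagents that add atoms: none
Why: DMAP-catalysed acylation should occur only at the secondary O6 hydroxyl, the tertiary C4 hydroxyl being too hindered; the C–O bond is not broken, so C6 keeps its configuration.

Step 10
Reactants: 18 (1S)-1-[(1S,2R,5R)-2-hydroxy-5-methyl-2-(propan-2-yl)-5-(prop-2-en-1-yl)cyclopentyl]-3-iodobut-3-en-1-yl 4-[(tert-butyldimethylsilyl)oxy]benzoate
Product: 20 (1S)-1-[(1S,2R,5R)-2-hydroxy-5-methyl-5-(2-oxoethyl)-2-(propan-2-yl)cyclopentyl]-3-iodobut-3-en-1-yl 4-[(tert-butyldimethylsilyl)oxy]benzoate, via vicinal diol 19 (not isolated)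
Conditions: OsO4 (2 mol%), NMO, acetone/H2O, 0 to 23 °C; then NaIO4, 23 °C
Reagents that add atoms: osmium tetroxide, O=[Os](=O)(=O)=O; N-methylmorpholine N-oxide, C[N+]1([O-])CCOCC1
Why: Catalytic dihydroxylation should select the electron-richer monosubstituted allyl alkene over the electron-poor, hindered iodoalkene, and periodate cleaves the diol (two-stage Lemieux–Johnson-type cleavage). The O6 ester prevents lactol formation and the trans C4 hydroxyl cannot reach C9.

Step 11
Reactants: 20 (1S)-1-[(1S,2R,5R)-2-hydroxy-5-methyl-5-(2-oxoethyl)-2-(propan-2-yl)cyclopentyl]-3-iodobut-3-en-1-yl 4-[(tert-butyldimethylsilyl)oxy]benzoate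
Product: 21 4β,9-dihydroxydauc-8(14)-en-6α-yl 4-[(tert-butyldimethylsilyl)oxy]benzoate (1R,4R,5S,6S; 9α and 9β epimers together)
Conditions: CrCl2 (excess), NiCl2 (2 mol%), degassed DMF, 23 °C, high dilution
Reagents that add atoms: none
Why: NiCl2 is reduced by CrCl2 to zerovalent nickel, which inserts into the C8–I bond; the alkenyl group passes to trivalent chromium and the alkenylchromium adds to the C9 aldehyde (intramolecular Nozaki–Hiyama–Kishi reaction, the closest known type being closures of iodoalkene aldehydes to medium-ring 2-methylenecycloalkanols). Ring B forms by 7-exo-trig attack of C8 on the aldehyde carbon, and the trans arrangement of the two arms on ring A keeps the chain ends within reach and leads directly to the trans-fused bicycle. The reagent adds to aldehydes only, so the aryl ester, the aryl silyl ether and the free tertiary hydroxyl should be left alone; the step needs this chemoselectivity and ring closure in preference to intermolecular coupling, the latter secured by high dilution. The new stereocentre C9 is governed by the face on which the C9–O–Cr bond lies in the closing twist-chair: the pseudo-equatorial site is preferred, but it is β when C10 lies on the twist-chair axis and α when C6 or C7 does, so either epimer may prevail. No facial selectivity is therefore demanded here, because both epimers of 21 give the same enone 22 in step 12 and C9 is fixed in step 13.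

Step 12
Reactants: 21 4β,9-dihydroxydauc-8(14)-en-6α-yl 4-[(tert-butyldimethylsilyl)oxy]benzoate (both C9 epimers)
Product: 22 4β-hydroxy-9-oxodauc-8(14)-en-6α-yl 4-[(tert-butyldimethylsilyl)oxy]benzoate (1R,4R,5S,6S)
Conditions: Dess–Martin periodinane, CH2Cl2, 0 °C
Reagents that add atoms: none
Why: Dess–Martin oxidation of the secondary allylic alcohol; both C9 epimers should converge on one cross-conjugated enone, and the hindered tertiary C4 hydroxyl is inert.

Step 13
Reactants: 22 4β-hydroxy-9-oxodauc-8(14)-en-6α-yl 4-[(tert-butyldimethylsilyl)oxy]benzoate
Product: 23 4β,9β-dihydroxydauc-8(14)-en-6α-yl 4-[(tert-butyldimethylsilyl)oxy]benzoate (1R,4R,5S,6S,9R)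
Conditions: NaBH4, CeCl3·7H2O, MeOH, −78 °C
Reagents that add atoms: none
Why: Luche reduction should give clean 1,2-reduction of the enone; hydride should enter C9 from the α face, because the angular C15 methyl screens the β face in each accessible twist-chair of ring B (axial α attack in one, blocked β-axial path in the others), which places the hydroxyl β (9R).

Step 14
Reactants: 23 4β,9β-dihydroxydauc-8(14)-en-6α-yl 4-[(tert-butyldimethylsilyl)oxy]benzoate
Product: 24 4β,9β-dihydroxydauc-8(14)-en-6α-yl 4-hydroxybenzoate (1R,4R,5S,6S,9R), the target
Conditions: Bu4NF, AcOH, THF, 0 °C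
Reagents that add atoms: none
Why: Fluoride cleaves the aryl Si–O bond far faster than it affects anything else; acetic acid buffers the phenoxide so that the ester should neither migrate nor hydrolyse.

## Compound list

1 | 3-ethoxycyclopent-2-en-1-one | CCOC1=CC(=O)CC1 | starting material
2 | allylmagnesium bromide | C=CC[Mg]Br | starting material
3 | bromomagnesium 1-allyl-3-ethoxycyclopent-2-en-1-olate (racemic) | CCOC1=CC(CC=C)(O[Mg]Br)CC1 | intermediate (not isolated)
4 | 3-(prop-2-en-1-yl)cyclopent-2-en-1-one | C=CCC1=CC(=O)CC1 | intermediate
5 | dimethylaluminium (3R)-3-methyl-3-(prop-2-en-1-yl)cyclopent-1-en-1-olate | C=CC[C@]1(C)C=C(O[Al](C)C)CC1 | intermediate (not isolated)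
6 | triethyl{[(3R)-3-methyl-3-(prop-2-en-1-yl)cyclopent-1-en-1-yl]oxy}silane | C=CC[C@]1(C)C=C(O[Si](CC)(CC)CC)CC1 | intermediate
7 | but-3-yn-1-ol | C#CCCO | starting material
8 | 3-iodobut-3-en-1-ol | C=C(I)CCO | intermediate
9 | 3-iodobut-3-enal | C=C(I)CC=O | intermediate
10 | lithium (3R)-3-methyl-3-(prop-2-en-1-yl)cyclopent-1-en-1-olate | C=CC[C@]1(C)C=C(O[Li])CC1 | intermediate (not isolated)
11 | chlorozinc (3R)-3-methyl-3-(prop-2-en-1-yl)cyclopent-1-en-1-olate | C=CC[C@]1(C)C=C(O[Zn]Cl)CC1 | intermediate (not isolated)
12 | (2S,3R)-2-[(1S)-1-hydroxy-3-iodobut-3-en-1-yl]-3-methyl-3-(prop-2-en-1-yl)cyclopentan-1-one | C=C(I)C[C@H](O)[C@@H]1[C@](C)(CCC1=O)CC=C | intermediate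
13 | (1R,2S,3R)-2-[(1S)-1-hydroxy-3-iodobut-3-en-1-yl]-3-methyl-1-(propan-2-yl)-3-(prop-2-en-1-yl)cyclopentan-1-ol | C=C(I)C[C@H](O)[C@@H]1[C@](C)(CC[C@@]1(O)C(C)C)CC=C | intermediate
14 | 4-hydroxybenzoic acid | OC(=O)c1ccc(O)cc1 | starting material
15 | tert-butyldimethylsilyl 4-[(tert-butyldimethylsilyl)oxy]benzoate | CC(C)(C)[Si](C)(C)OC(=O)c1ccc(O[Si](C)(C)C(C)(C)C)cc1 | intermediate (not isolated)
16 | 4-[(tert-butyldimethylsilyl)oxy]benzoic acid | CC(C)(C)[Si](C)(C)Oc1ccc(C(=O)O)cc1 | intermediate
17 | 4-[(tert-butyldimethylsilyl)oxy]benzoyl chloride | CC(C)(C)[Si](C)(C)Oc1ccc(C(=O)Cl)cc1 | intermediate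
18 | (1S)-1-[(1S,2R,5R)-2-hydroxy-5-methyl-2-(propan-2-yl)-5-(prop-2-en-1-yl)cyclopentyl]-3-iodobut-3-en-1-yl 4-[(tert-butyldimethylsilyl)oxy]benzoate | C=C(I)C[C@H](OC(=O)c1ccc(O[Si](C)(C)C(C)(C)C)cc1)[C@@H]2[C@](C)(CC[C@@]2(O)C(C)C)CC=C | intermediate
19 | ester 18 with the allyl group turned into 2,3-dihydroxypropyl (both epimers at the new carbinol) | C=C(I)C[C@H](OC(=O)c1ccc(O[Si](C)(C)C(C)(C)C)cc1)[C@@H]2[C@](C)(CC[C@@]2(O)C(C)C)CC(O)CO | intermediate (not isolated)
20 | (1S)-1-[(1S,2R,5R)-2-hydroxy-5-methyl-5-(2-oxoethyl)-2-(propan-2-yl)cyclopentyl]-3-iodobut-3-en-1-yl 4-[(tert-butyldimethylsilyl)oxy]benzoate | C=C(I)C[C@H](OC(=O)c1ccc(O[Si](C)(C)C(C)(C)C)cc1)[C@@H]2[C@](C)(CC[C@@]2(O)C(C)C)CC=O | intermediate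
21 | 4β,9-dihydroxydauc-8(14)-en-6α-yl 4-[(tert-butyldimethylsilyl)oxy]benzoate (1R,4R,5S,6S; 9α and 9β epimers together, C9 left open) | C=C1C[C@H](OC(=O)c3ccc(O[Si](C)(C)C(C)(C)C)cc3)[C@@H]2[C@](C)(CC[C@@]2(O)C(C)C)CC1O | intermediate
22 | 4β-hydroxy-9-oxodauc-8(14)-en-6α-yl 4-[(tert-butyldimethylsilyl)oxy]benzoate (1R,4R,5S,6S) | C=C1C[C@H](OC(=O)c3ccc(O[Si](C)(C)C(C)(C)C)cc3)[C@@H]2[C@](C)(CC[C@@]2(O)C(C)C)CC1=O | intermediate
23 | 4β,9β-dihydroxydauc-8(14)-en-6α-yl 4-[(tert-butyldimethylsilyl)oxy]benzoate (1R,4R,5S,6S,9R) | C=C1C[C@H](OC(=O)c3ccc(O[Si](C)(C)C(C)(C)C)cc3)[C@@H]2[C@](C)(CC[C@@]2(O)C(C)C)C[C@H]1O | intermediate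
24 | 4β,9β-dihydroxydauc-8(14)-en-6α-yl 4-hydroxybenzoate (1R,4R,5S,6S,9R) | C=C1C[C@H](OC(=O)c2ccc(O)cc2)[C@@H]2[C@](C)(CC[C@@]2(O)C(C)C)C[C@H]1O | target

## Step count and least certain steps

Total step count: 14. Longest linear sequence: 10 steps (from 1 through steps 1, 2, 5, 6, 9, 10, 11, 12, 13 and 14). The aldehyde branch (steps 3 and 4) and the acid chloride branch (steps 7 and 8) are each two steps.

**Step 11 (key step).** The most likely failure is premature protonation of the alkenyl metal, so that iodine is lost without C–C bond formation. Seven-ring closure is slow and the substrate carries its own proton source in the C4 hydroxyl; intermolecular coupling is the second risk. The fallback removes the internal proton source and sets out from 18. N-(Trimethylsilyl)imidazole silylates the tertiary hydroxyl to give the C4 trimethylsilyl ether of 18 F1. The OsO4/NMO then NaIO4 sequence of step 10 gives the C4 trimethylsilyl ether of 20 F2. Closure with CrCl2/NiCl2 gives the C4 trimethylsilyl ether of 21 F3. PPTS in MeOH then takes off the trimethylsilyl group and the route is rejoined at 21.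

**Step 5.** The most likely failure is erosion of simple diastereoselection at C6. The quaternary neighbour crowds the chair arrangement, so open or boat transition states may compete; proton transfer from the acidic α-position of 9 to the enolate is a further risk. The fallback uses the wrong epimer productively and sets out from 6. The C6 epimer of 12 F4 is carried through the iPrMgCl/CeCl3 addition of step 6 to the C6 epimer of 13 F5. F5 is then esterified with acid 16 under Mitsunobu conditions (PPh3, DIAD), which inverts C6 and rejoins the route at 18.

**Step 6.** The most likely failure is enolisation of the hindered ketone or retro-aldol cleavage of the metal aldolate in place of addition, because the first equivalent of reagent turns the C6 hydroxyl into an alkoxide. The fallback sets out from 12. Et3SiCl and imidazole give the C6 triethylsilyl ether of 12 F6. With no aldolate present, iPrMgCl/CeCl3 addition gives the C6 triethylsilyl ether of 13 F7. PPTS in MeOH removes the silyl group and the route is rejoined at 13.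

**Step 10.** The most likely failure is competing osmylation of the iodoalkene or oxidation at iodine during the longer exposure needed for a neopentyl-type allyl group. The fallback sets out from 18. mCPBA, an electrophilic oxidant that should leave the electron-poor iodoalkene alone, gives the terminal epoxide of 18 F8. H5IO6 hydrolyses and cleaves the epoxide and the route is rejoined at 20.

**Step 13.** The most likely failure is poor facial selectivity, if the flexibility of ring B lets hydride reach the β face. The fallback replaces substrate control by reagent control. From 22, reduction with (S)-2-methyl-CBS-oxazaborolidine and catecholborane, with the alkenyl group taken as the large substituent, should deliver hydride to the α face and arrive at 23. No new compound lies on this path, and any 9α alcohol can be returned to 22 by step 12.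

## Further compounds

F1 | step 11 | C4 trimethylsilyl ether of 18 | C=C(I)C[C@H](OC(=O)c1ccc(O[Si](C)(C)C(C)(C)C)cc1)[C@@H]2[C@](C)(CC[C@@]2(O[Si](C)(C)C)C(C)C)CC=C
F2 | step 11 | C4 trimethylsilyl ether of 20 | C=C(I)C[C@H](OC(=O)c1ccc(O[Si](C)(C)C(C)(C)C)cc1)[C@@H]2[C@](C)(CC[C@@]2(O[Si](C)(C)C)C(C)C)CC=O
F3 | step 11 | C4 trimethylsilyl ether of 21 (both C9 epimers) | C=C1C[C@H](OC(=O)c3ccc(O[Si](C)(C)C(C)(C)C)cc3)[C@@H]2[C@](C)(CC[C@@]2(O[Si](C)(C)C)C(C)C)CC1O
F4 | step 5 | (2S,3R)-2-[(1R)-1-hydroxy-3-iodobut-3-en-1-yl]-3-methyl-3-(prop-2-en-1-yl)cyclopentan-1-one (C6 epimer of 12) | C=C(I)C[C@@H](O)[C@@H]1[C@](C)(CCC1=O)CC=C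
F5 | step 5 | (1R,2S,3R)-2-[(1R)-1-hydroxy-3-iodobut-3-en-1-yl]-3-methyl-1-(propan-2-yl)-3-(prop-2-en-1-yl)cyclopentan-1-ol (C6 epimer of 13) | C=C(I)C[C@@H](O)[C@@H]1[C@](C)(CC[C@@]1(O)C(C)C)CC=C
F6 | step 6 | C6 triethylsilyl ether of 12 | C=C(I)C[C@H](O[Si](CC)(CC)CC)[C@@H]1[C@](C)(CCC1=O)CC=C
F7 | step 6 | C6 triethylsilyl ether of 13 | C=C(I)C[C@H](O[Si](CC)(CC)CC)[C@@H]1[C@](C)(CC[C@@]1(O)C(C)C)CC=C
F8 | step 10 | terminal epoxide of 18 (both epimers at the oxirane carbon) | C=C(I)C[C@H](OC(=O)c1ccc(O[Si](C)(C)C(C)(C)C)cc1)[C@@H]2[C@](C)(CC[C@@]2(O)C(C)C)CC3CO3
F0 | step 13 | none | none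
A1 | alternative 1 | (5R)-2-diazo-5-[2,5-dimethoxy-4-(methoxymethyl)phenyl]-6-methyl-5-(triethylsilyloxy)heptan-3-one | CC(=[N+]=[N-])C(=O)C[C@@](O[Si](CC)(CC)CC)(C(C)C)c1cc(OC)c(COC)cc1OC
A2 | alternative 1 | 4,7-dimethoxy-6-(methoxymethyl)-8a-methyl-3-(propan-2-yl)-3-(triethylsilyloxy)-2,3-dihydroazulen-1(8aH)-one | COCC1=CC(OC)=C2[C@](C)(C(=O)C[C@@]2(O[Si](CC)(CC)CC)C(C)C)C=C1OC
A3 | alternative 2 | 10-(4-methyl-3-oxopentyl)-1,4-dioxaspiro[4.6]undec-9-en-8-one | CC(C)C(=O)CCC1=CC(=O)CCC2(C1)OCCO2
A4 | alternative 2 | 9,9-(ethylenedioxy)-4β-hydroxydaucan-6-one | C1CC(=O)[C@@H]2[C@](C)(CC[C@@]2(O)C(C)C)CC13OCCO3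
A5 | alternative 3 | (2E,6E)-farnesyl diphosphate | CC(C)=CCC/C(C)=C/CC/C(C)=C/COP(=O)(O)OP(=O)(O)O
A6 | alternative 3 | dauc-8-en-4β-ol | CC=1CC[C@@H]2[C@](C)(CC[C@@]2(O)C(C)C)CC=1
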